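Ring B is disconnected at the C5–C6 bond (labdane numbering; ring A is C1–C5/C10, ring B is C5–C10). A C5 radical, flanked by C4 and the quaternary C10, is released from a ring A 4,5-epoxide by Cp2TiCl and adds to C6 of a vinyl ketone whose carbonyl is C8. One operation closes ring B, sets the trans ring fusion at C5 and leaves oxygen at C4 and C8, the handles for the C4 quaternary centre and the C8 exocyclic methylene. The precursor is a monocyclic epoxycyclohexane with the C10 quaternary centre, assembled by Claisen rearrangement with chirality transfer from (S)-3-methylcyclohex-2-en-1-ol and a citronellol-derived chain.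

Key step: step 9

Remark: positions follow labdane numbering (C17 = methylene carbon on C8, C18/C19 = methyl and oxygenated carbon on C4, C20 = methyl on C10, C11–C16 = side chain); C9, epimerizable next to the C8 carbonyl, and the oxygen-bearing C4/C5 carbons are carried as mixtures in 11–15 and written without descriptors until they converge (C9 in step 10, C4 in step 11).

Step 1
Reactants: 1 (R)-citronellol
Product: 2 (R)-citronellyl triisopropylsilyl ether
Conditions: iPr3SiCl, imidazole, DMF, 20 °C
Reagents that add atoms: chlorotriisopropylsilane (CC(C)[Si](Cl)(C(C)C)C(C)C)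
Why: Silyl ether formation protects the future C15 oxygen with a group that should survive low-valent titanium, LiN(iPr)2, Li/NH3 and LiAlH4.

Step 2
Reactants: 2 (R)-citronellyl triisopropylsilyl ether
Product: 4 (4R)-4-methyl-6-(triisopropylsilyloxy)hexanal, via ozonide 3 (not isolated)
Conditions: O3, CH2Cl2, −78 °C; then PPh3, −78 → 20 °C
Reagents that add atoms: ozone (O=[O+][O-])
Why: Ozonolysis with reductive work-up cleaves the trisubstituted alkene to the aldehyde whose carbonyl carbon becomes C9, without touching the C13 stereocenter.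

Step 3
Reactants: 4 (4R)-4-methyl-6-(triisopropylsilyloxy)hexanal
Product: 5 (3R)-6,6-dibromo-3-methylhexyl triisopropylsilyl ether
Conditions: (PhO)3P, Br2, CH2Cl2, −78 → 20 °C
Reagents that add atoms: bromine (BrBr)
Why: Deoxygenative geminal dibromination of the aldehyde by the triphenyl phosphite–bromine adduct should give the 1,1-dibromide needed for the alkylidenation.

Step 4
Reactants: 6 3-methylcyclohex-2-en-1-one
Product: 7 (S)-3-methylcyclohex-2-en-1-ol
Conditions: (R)-2-methyl-CBS-oxazaborolidine (10 mol %), catecholborane, toluene, −78 °C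
Reagents that add atoms: none
Why: Corey–Bakshi–Shibata reduction, in which the oxazaborolidine binds the ketone with the alkenyl arm as the large group and delivers hydride to one carbonyl face, should set the (S) carbinol centre that is later relayed to C10.

Step 5
Reactants: 7 (S)-3-methylcyclohex-2-en-1-ol; 8 3-chloropropanoyl chloride
Product: 9 (S)-3-methylcyclohex-2-en-1-yl 3-chloropropanoate
Conditions: pyridine, CH2Cl2, 0 °C
Reagents that add atoms: none
Why: Acylation of the allylic alcohol by the acid chloride at low temperature should form the ester without allylic ionization, so the carbinol configuration is kept.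

Step 6
Reactants: 9 (S)-3-methylcyclohex-2-en-1-yl 3-chloropropanoate; 5 (3R)-6,6-dibromo-3-methylhexyl triisopropylsilyl ether
Product: 10 (S)-3-methylcyclohex-2-en-1-yl (3Z,7R)-1-chloro-7-methyl-9-(triisopropylsilyloxy)non-3-en-3-yl ether
Conditions: TiCl4, TMEDA, Zn, PbCl2 (cat.), THF, 25 °C
Reagents that add atoms: none
Why: Takai–Utimoto alkylidenation of the ester carbonyl by the titanium–zinc reagent from the dibromide should give the Z enol ether, an allyl vinyl ether in which the ester carbon (C8) and the dibromide carbon (C9) are joined.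

Step 7
Reactants: 10 allyl vinyl ether
Product: 12 vinyl ketone (7R)-7-methyl-4-[(1R)-1-methylcyclohex-2-en-1-yl]-9-(triisopropylsilyloxy)non-1-en-3-one, via beta-chloro ketone 11 (not isolated)
Conditions: toluene, 110 °C; then Et3N, 20 °C
Reagents that add atoms: none
Why: The Claisen rearrangement forms the C9–C10 bond suprafacially on the ring face that carried the C–O bond, so the carbinol configuration is transferred to the quaternary C10, and E1cB loss of HCl then unveils the vinyl ketone (C9 forms as an inconsequential epimer mixture).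

Step 8
Reactants: 12 vinyl ketone
Product: 13 epoxy vinyl ketone (4,5-epoxide of ring A in 12)
Conditions: mCPBA, CH2Cl2, 0 °C
Reagents that add atoms: 3-chloroperbenzoic acid (OOC(=O)c1cccc(Cl)c1)
Why: Prilezhaev epoxidation is chemoselective for the electron-rich ring alkene over the electron-poor vinyl ketone, and either epoxide face serves because C4 ends as a ketone.

Step 9
Reactants: 13 epoxy vinyl ketone
Product: 14 trans-fused bicyclic hydroxy ketone, 4-hydroxy-15-(triisopropylsilyloxy)-17,18,19-trinorlabdan-8-one (H5 anti to the C10 methyl; C4 and C9 epimer mixture)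
Conditions: Cp2TiCl2 (2.2 equiv), Zn dust, THF, 20 °C, slow addition of 13; then 1 M HCl
Reagents that add atoms: none
Why: Cp2TiCl (trivalent titanium) coordinates the epoxide oxygen and breaks the C5–O bond homolytically, titanium staying on the less hindered C4 while the congested C5 next to the quaternary C10 becomes a secondary, nucleophilic radical that adds to the terminal carbon C6 of the vinyl ketone; the alpha-keto radical at C7 is reduced by a second Cp2TiCl to a titanium enolate that is protonated on work-up. The closest known reaction type is the Nugent–RajanBabu reductive epoxide opening with radical conjugate addition to an acceptor alkene, used here intramolecularly. Ring B closes in the 6-endo-trig mode, because the radical attacks the beta-carbon of the enone, whereas 5-exo attack at C7 would be anti-Michael and give an unstabilized primary radical. The one new stereocenter that must be controlled, C5, is set by a chair-like transition state built on the chair of ring A, in which the branched C9 chain is equatorial and the C10 methyl axial, so that C6 bonds to C5 from the equatorial direction and H5 ends axial and anti to the C10 methyl (trans-decalin), as in the second ring closure of radical polyene cyclizations. The step needs regioselective opening toward the C5 radical, which the quaternary C10 secures (a C4 radical could not cyclize productively), and equatorial rather than axial attack at C5, which the equatorial C9 anchor favours; C4 and C9 need no control, since C4 becomes a ketone and C9 is equilibrated in step 10.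

Step 10
Reactants: 14 hydroxy ketone
Product: 15 15-(triisopropylsilyloxy)-18,19-dinorlabd-8(17)-en-4-ol (C5, C9, C10, C13 as in the target; C4 epimers)
Conditions: Ph3PCH3Br, KOtBu (excess), toluene, 20 → 90 °C
Reagents that add atoms: methyltriphenylphosphonium bromide (C[P+](c1ccccc1)(c1ccccc1)c1ccccc1.[Br-])
Why: Wittig methylenation of the C8 ketone installs C17, and the excess base should first equilibrate C9 through the enolate to the epimer with the equatorial side chain (H9 anti to the C10 methyl), which the olefination then locks.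

Step 11
Reactants: 15 homoallylic-ring alcohol
Product: 16 (5S,9R,10S,13R)-15-(triisopropylsilyloxy)-18,19-dinorlabd-8(17)-en-4-one
Conditions: Dess–Martin periodinane, CH2Cl2, 20 °C
Reagents that add atoms: none
Why: Dess–Martin oxidation of the secondary alcohol gives the C4 ketone under neutral conditions that should neither epimerize C5 nor isomerize the exocyclic alkene.

Step 12
Reactants: 16 C4 ketone
Product: 18 C3–C4 enol triflate of ketone 16, via lithium enolate 17 (not isolated)
Conditions: LiN(iPr)2, THF, −78 °C; then PhNTf2, −78 → 0 °C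
Reagents that add atoms: N-phenylbis(trifluoromethanesulfonimide) (O=S(=O)(N(c1ccccc1)S(=O)(=O)C(F)(F)F)C(F)(F)F)
Why: Kinetic deprotonation removes a C3 methylene proton and not the hindered ring-fusion proton at C5, and O-sulfonylation of the enolate gives the enol triflate with C5 intact.

Step 13
Reactants: 18 enol triflate
Product: 19 methyl 15-(triisopropylsilyloxy)-18-norlabda-3,8(17)-dien-19-oate
Conditions: Pd(OAc)2 (5 mol %), PPh3, CO (1 atm), MeOH, Et3N, DMF, 60 °C
Reagents that add atoms: carbon monoxide ([C-]#[O+]); methanol (CO)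
Why: Palladium-catalysed methoxycarbonylation of the enol triflate (oxidative addition to zerovalent palladium, CO insertion, methanolysis) introduces C19 as a conjugated ester.

Step 14
Reactants: 19 unsaturated ester
Product: 21 methyl (4R,5S,9R,10S,13R)-15-(triisopropylsilyloxy)labd-8(17)-en-19-oate, via lithium ester enolate 20 (not isolated)
Conditions: Li, NH3 (l), THF, t-BuOH (1 equiv), −78 °C; then MeI, −78 → −33 °C
Reagents that add atoms: iodomethane (CI)
Why: Dissolving-metal conjugate reduction gives the C4 ester enolate regiospecifically, and its methylation (reductive alkylation) should occur from the equatorial direction, away from the 1,3-diaxial C10 methyl, so that the new methyl (C18) is equatorial and the ester (C19) axial.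

Step 15
Reactants: 21 quaternary methyl ester
Product: 22 (4R,5S,9R,10S,13R)-15-(triisopropylsilyloxy)labd-8(17)-en-19-ol
Conditions: LiAlH4, THF, 0 → 20 °C
Reagents that add atoms: none
Why: Hydride reduction of the hindered ester gives the neopentyl C19 alcohol, while the silyl ether and the alkene are inert.

Step 16
Reactants: 22 C19 alcohol; 23 (R)-2-methylbutanoic acid
Product: 24 (4R,5S,9R,10S,13R)-15-(triisopropylsilyloxy)labd-8(17)-en-19-yl (2R)-2-methylbutanoate
Conditions: DCC, DMAP (cat.), CH2Cl2, 20 °C
Reagents that add atoms: none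
Why: Steglich esterification acylates the C19 alcohol through the acylpyridinium without a base strong enough to enolize the alpha stereocenter of the acid.

Step 17
Reactants: 24 silyl ether ester
Product: 25 (4R,5S,9R,10S,13R)-15-hydroxylabd-8(17)-en-19-yl (2R)-2-methylbutanoate
Conditions: Bu4NF, THF, 20 °C
Reagents that add atoms: none
Why: Fluoride-induced desilylation frees the C15 alcohol, and the hindered C19 ester should neither cleave nor migrate.

Step 18
Reactants: 25 primary alcohol
Product: 26 (4R,5S,9R,10S,13R)-19-[(2R)-2-methylbutanoyloxy]labd-8(17)-en-15-oic acid (CNP0365997.1)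
Conditions: TEMPO (cat.), PhI(OAc)2, MeCN/H2O (1:1), 20 °C
Reagents that add atoms: water (O)
Why: TEMPO (oxoammonium) oxidation takes the primary alcohol through the aldehyde hydrate to the carboxylic acid without touching the 1,1-disubstituted alkene or the ester.

Compound list

1 | (R)-citronellol, (3R)-3,7-dimethyloct-6-en-1-ol | CC(C)=CCC[C@@H](C)CCO | starting material
2 | (R)-citronellyl triisopropylsilyl ether | CC(C)=CCC[C@@H](C)CCO[Si](C(C)C)(C(C)C)C(C)C | intermediate
3 | ozonide of 2 (3,3-dimethyl-1,2,4-trioxolane carrying the side chain at C5; not isolated) | CC1(C)OOC(CC[C@@H](C)CCO[Si](C(C)C)(C(C)C)C(C)C)O1 | intermediate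
4 | (4R)-4-methyl-6-(triisopropylsilyloxy)hexanal | O=CCC[C@@H](C)CCO[Si](C(C)C)(C(C)C)C(C)C | intermediate
5 | (3R)-6,6-dibromo-3-methylhexyl triisopropylsilyl ether | BrC(Br)CC[C@@H](C)CCO[Si](C(C)C)(C(C)C)C(C)C | intermediate
6 | 3-methylcyclohex-2-en-1-one | CC1=CC(=O)CCC1 | starting material
7 | (S)-3-methylcyclohex-2-en-1-ol | CC1=C[C@@H](O)CCC1 | intermediate
8 | 3-chloropropanoyl chloride | O=C(Cl)CCCl | starting material
9 | (S)-3-methylcyclohex-2-en-1-yl 3-chloropropanoate | CC1=C[C@@H](OC(=O)CCCl)CCC1 | intermediate
10 | (S)-3-methylcyclohex-2-en-1-yl (3Z,7R)-1-chloro-7-methyl-9-(triisopropylsilyloxy)non-3-en-3-yl ether | CC1=C[C@@H](O/C(CCCl)=C\CC[C@@H](C)CCO[Si](C(C)C)(C(C)C)C(C)C)CCC1 | intermediate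
11 | (7R)-1-chloro-7-methyl-4-[(1R)-1-methylcyclohex-2-en-1-yl]-9-(triisopropylsilyloxy)nonan-3-one (epimers at chain C4 = C9; not isolated) | ClCCC(=O)C(CC[C@@H](C)CCO[Si](C(C)C)(C(C)C)C(C)C)[C@@]1(C)C=CCCC1 | intermediate
12 | (7R)-7-methyl-4-[(1R)-1-methylcyclohex-2-en-1-yl]-9-(triisopropylsilyloxy)non-1-en-3-one (epimers at chain C4 = C9) | C=CC(=O)C(CC[C@@H](C)CCO[Si](C(C)C)(C(C)C)C(C)C)[C@@]1(C)C=CCCC1 | intermediate
13 | epoxy vinyl ketone: 12 with the ring alkene (C4=C5) as cis-epoxide (C10 and C13 as in 12; epoxide face and C9 mixtures) | C=CC(=O)C(CC[C@@H](C)CCO[Si](C(C)C)(C(C)C)C(C)C)[C@@]1(C)C2OC2CCC1 | intermediate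
14 | 4-hydroxy-15-(triisopropylsilyloxy)-17,18,19-trinorlabdan-8-one, trans-fused (H5 anti to C10 methyl; C4 and C9 epimers) | O=C1CC[C@@H]2C(O)CCC[C@@]2(C)C1CC[C@@H](C)CCO[Si](C(C)C)(C(C)C)C(C)C | intermediate
15 | 15-(triisopropylsilyloxy)-18,19-dinorlabd-8(17)-en-4-ol (5S,9R,10S,13R; C4 epimers) | C=C1CC[C@@H]2C(O)CCC[C@@]2(C)[C@@H]1CC[C@@H](C)CCO[Si](C(C)C)(C(C)C)C(C)C | intermediate
16 | (5S,9R,10S,13R)-15-(triisopropylsilyloxy)-18,19-dinorlabd-8(17)-en-4-one | C=C1CC[C@@H]2C(=O)CCC[C@@]2(C)[C@@H]1CC[C@@H](C)CCO[Si](C(C)C)(C(C)C)C(C)C | intermediate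
17 | lithium C3–C4 enolate of 16 (not isolated) | C=C1CC[C@@H]2C(O[Li])=CCC[C@@]2(C)[C@@H]1CC[C@@H](C)CCO[Si](C(C)C)(C(C)C)C(C)C | intermediate
18 | 15-(triisopropylsilyloxy)-18,19-dinorlabda-3,8(17)-dien-4-yl trifluoromethanesulfonate | C=C1CC[C@@H]2C(OS(=O)(=O)C(F)(F)F)=CCC[C@@]2(C)[C@@H]1CC[C@@H](C)CCO[Si](C(C)C)(C(C)C)C(C)C | intermediate
19 | methyl 15-(triisopropylsilyloxy)-18-norlabda-3,8(17)-dien-19-oate | C=C1CC[C@@H]2C(C(=O)OC)=CCC[C@@]2(C)[C@@H]1CC[C@@H](C)CCO[Si](C(C)C)(C(C)C)C(C)C | intermediate
20 | lithium enolate of the C19 methyl ester, exocyclic at C4 (not isolated) | C=C1CC[C@@H]2C(=C(O[Li])OC)CCC[C@@]2(C)[C@@H]1CC[C@@H](C)CCO[Si](C(C)C)(C(C)C)C(C)C | intermediate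
21 | methyl (4R,5S,9R,10S,13R)-15-(triisopropylsilyloxy)labd-8(17)-en-19-oate | C=C1CC[C@@H]2[C@](C)(C(=O)OC)CCC[C@@]2(C)[C@@H]1CC[C@@H](C)CCO[Si](C(C)C)(C(C)C)C(C)C | intermediate
22 | (4R,5S,9R,10S,13R)-15-(triisopropylsilyloxy)labd-8(17)-en-19-ol | C=C1CC[C@@H]2[C@](C)(CO)CCC[C@@]2(C)[C@@H]1CC[C@@H](C)CCO[Si](C(C)C)(C(C)C)C(C)C | intermediate
23 | (R)-2-methylbutanoic acid | CC[C@@H](C)C(=O)O | starting material
24 | (4R,5S,9R,10S,13R)-15-(triisopropylsilyloxy)labd-8(17)-en-19-yl (2R)-2-methylbutanoate | C=C1CC[C@@H]2[C@](C)(COC(=O)[C@H](C)CC)CCC[C@@]2(C)[C@@H]1CC[C@@H](C)CCO[Si](C(C)C)(C(C)C)C(C)C | intermediate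
25 | (4R,5S,9R,10S,13R)-15-hydroxylabd-8(17)-en-19-yl (2R)-2-methylbutanoate | C=C1CC[C@@H]2[C@](C)(COC(=O)[C@H](C)CC)CCC[C@@]2(C)[C@@H]1CC[C@@H](C)CCO | intermediate
26 | (4R,5S,9R,10S,13R)-19-[(2R)-2-methylbutanoyloxy]labd-8(17)-en-15-oic acid | C=C1CC[C@@H]2[C@](C)(COC(=O)[C@H](C)CC)CCC[C@@]2(C)[C@@H]1CC[C@@H](C)CC(=O)O | target

Total step count: 18. Longest linear sequence: 16 steps (steps 1–3 and 6–18).

Steps most likely to fail

Step 9. The C5 radical may be reduced to the alkene by a second Cp2TiCl before it cyclizes, or it may attack C6 from the axial face, so that the ring fusion forms as a cis/trans mixture (poor facial selectivity at C5). In the fallback the ring-fusion configuration is set by dissolving-metal protonation instead of by the radical closure. It sets out from ketone 16, taken on as obtained through steps 10 and 11. Enolization under equilibrating conditions (KN(SiMe3)2, 0.95 equiv, THF, 20 °C) and trapping with PhNTf2 should give the more substituted C4–C5 enol triflate F1. Methoxycarbonylation as in step 13 then gives the tetrasubstituted unsaturated ester F2. Li in NH3 followed by MeI, as in step 14, protonates C5 axially, anti to the C10 methyl, and methylates C4, which brings the route back at 21.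

Step 6. The alkylidenation may stall, or the low-valent titanium–zinc reagent may reduce or eliminate the chloro ester, while the dibromide 5 is consumed in excess. In the fallback the C9–C10 bond is made by an Ireland–Claisen rearrangement instead; it sets out from aldehyde 4 and alcohol 7. Aldehyde 4 is homologated by one carbon: CHCl3 with KOH gives the trichloromethyl carbinol F3, and NaBH4/NaOH (Jocic-type reductive homologation) gives the heptanoic acid F4. Esterification with 7 (DCC, DMAP) gives the allylic ester F5. LiN(iPr)2 and Me3SiCl (THF, −78 → 65 °C) rearrange its silyl ketene acetal with the same suprafacial transfer to C10 and give the acid F6. Coupling with MeNHOMe gives the Weinreb amide F7, which CH2=CHMgBr converts into vinyl ketone 12, where the route is rejoined.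

Step 14. The enolate may be protonated instead of methylated, or the ester may be over-reduced by the dissolving metal, so that the one-pot reductive alkylation is lost. In the fallback reduction and alkylation are separated, setting out from 19. Mg in MeOH reduces the conjugated ester to the saturated ester F8 (C4 epimers). Deprotonation with LiN(iPr)2 (THF, −78 °C) and methylation with MeI from the same equatorial direction then return the route to 21.

Further compounds

F1 | step 9 | 15-(triisopropylsilyloxy)-18,19-dinorlabda-4,8(17)-dien-4-yl trifluoromethanesulfonate (C4=C5 enol triflate) | C=C1CCC2=C(OS(=O)(=O)C(F)(F)F)CCC[C@@]2(C)[C@@H]1CC[C@@H](C)CCO[Si](C(C)C)(C(C)C)C(C)C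
F2 | step 9 | methyl 15-(triisopropylsilyloxy)-18-norlabda-4,8(17)-dien-19-oate (tetrasubstituted unsaturated ester) | C=C1CCC2=C(C(=O)OC)CCC[C@@]2(C)[C@@H]1CC[C@@H](C)CCO[Si](C(C)C)(C(C)C)C(C)C
F3 | step 6 | (5R)-1,1,1-trichloro-5-methyl-7-(triisopropylsilyloxy)heptan-2-ol (C2 epimers) | OC(CC[C@@H](C)CCO[Si](C(C)C)(C(C)C)C(C)C)C(Cl)(Cl)Cl
F4 | step 6 | (5R)-5-methyl-7-(triisopropylsilyloxy)heptanoic acid | OC(=O)CCC[C@@H](C)CCO[Si](C(C)C)(C(C)C)C(C)C
F5 | step 6 | (S)-3-methylcyclohex-2-en-1-yl (5R)-5-methyl-7-(triisopropylsilyloxy)heptanoate | CC1=C[C@@H](OC(=O)CCC[C@@H](C)CCO[Si](C(C)C)(C(C)C)C(C)C)CCC1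
F6 | step 6 | (5R)-5-methyl-2-[(1R)-1-methylcyclohex-2-en-1-yl]-7-(triisopropylsilyloxy)heptanoic acid (C2 epimers) | OC(=O)C(CC[C@@H](C)CCO[Si](C(C)C)(C(C)C)C(C)C)[C@@]1(C)C=CCCC1
F7 | step 6 | N-methoxy-N-methyl amide of F6 (Weinreb amide) | CON(C)C(=O)C(CC[C@@H](C)CCO[Si](C(C)C)(C(C)C)C(C)C)[C@@]1(C)C=CCCC1
F8 | step 14 | methyl 15-(triisopropylsilyloxy)-18-norlabd-8(17)-en-19-oate (C4 epimers) | C=C1CC[C@@H]2C(C(=O)OC)CCC[C@@]2(C)[C@@H]1CC[C@@H](C)CCO[Si](C(C)C)(C(C)C)C(C)C
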